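**Retrosynthetic overview** (rings lettered A to F from the 2,4,6-trihydroxyphenoxy end; all six rings are bought as aromatics, so "ring order" means the order of the five diaryl C–O bonds)
1. Rings C and E both come from phenol 1 via its quinone monoketal 2, and rings B and D both come from bromophenol 3. The B–O–C (= D–O–E) bond is made first, once, by a new acid-catalysed ketal aryloxylation (2 + 3, via 4 and 5) giving the bifunctional dimer 6.
2. E–O–F: 6 + boronic acid 7 (Chan–Lam) gives bromide 8 (rings D, E, F). A–O–B: 6 + phenol 9 (Ullmann) gives phenol 10 (rings A, B, C).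
3. C–O–D is the last disconnection: 10 + 8 (Ullmann) gives hexadeca-O-methyl ether 11.
4. Global O-demethylation of 11 gives target 12.

Assumption: the target has no stereocentre and rotates freely about all diaryl ether bonds, so it is achiral and there is no enantiomer to select; 1, 3, 7 and 9 are taken as catalogue compounds.

**Step 1**
Reactants: 1 2,3,4-trimethoxyphenol
Product: 2 2,3,4,4-tetramethoxycyclohexa-2,5-dien-1-one
Conditions: PhI(OAc)2 (1.1 equiv), MeOH, 0 °C → rt, 30 min
Reagents that add atoms: methanol, CO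
Why: Oxidative dearomatisation of a para-methoxyphenol by the trivalent iodine reagent, with methanol trapping the methoxy-bearing para carbon, is the standard preparation of para-quinone monoketals.

**Step 2**
Reactants: 2 2,3,4,4-tetramethoxycyclohexa-2,5-dien-1-one; 3 4-bromo-2,6-dimethoxyphenol
Product: 6 6-(4-bromo-2,6-dimethoxyphenoxy)-2,3,4-trimethoxyphenol, via phenoxenium ion 4 (not isolated), via aryloxy-dienone adduct 5 (not isolated)
Conditions: 3 (3 equiv), (PhO)2P(O)OH (10 mol%), 5 Å MS, HFIP–CH2Cl2 (1:4), −20 → 0 °C; 2 added over 2 h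
Reagents that add atoms: none
Why: Proposed new method: an O-selective, acid-catalysed SN2′-type aryloxylation of a quinone monoketal, in which diphenyl phosphate ionises the ketal (loss of MeOH) to the phosphate-paired 2,3,4-trimethoxyphenoxenium ion 4 with charge at C2, C4 and C6, the phosphate hydrogen-bonds the O–H of 3 (whose ortho and para carbons are blocked and whose two remaining ring CH sites are flanked by Br and OMe and deactivated by Br) so that oxygen is the only accessible nucleophilic atom, attack at the substituted C2 or C4 only gives reversible ketal exchange, and attack at the unsubstituted C6 gives dienone 5, which tautomerises irreversibly to the ortho-aryloxyphenol 6 (a base-mediated Michael pathway would instead give the meta isomer); the closest known reaction type is the Brønsted-acid-promoted coupling of quinone monoketals with electron-rich arenes to give ortho-arylphenols, so far a C–C bond formation with carbon nucleophiles.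

**Step 3**
Reactants: 6 6-(4-bromo-2,6-dimethoxyphenoxy)-2,3,4-trimethoxyphenol; 7 (3,4,5-trimethoxyphenyl)boronic acid
Product: 8 5-bromo-1,3-dimethoxy-2-[3,4,5-trimethoxy-2-(3,4,5-trimethoxyphenoxy)phenoxy]benzene
Conditions: Cu(OAc)2 (30 mol%), pyridine (5 equiv), 7 (2.5 equiv), 4 Å MS, CH2Cl2, O2 (balloon), rt, 36 h
Reagents that add atoms: none
Why: Chan–Lam oxidative O-arylation (transmetalation to divalent copper, oxidation to a trivalent copper aryl phenoxide, reductive elimination) accepts di-ortho-substituted phenols at room temperature and leaves the aryl bromide untouched.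

**Step 4**
Reactants: 6 6-(4-bromo-2,6-dimethoxyphenoxy)-2,3,4-trimethoxyphenol; 9 2,4,6-trimethoxyphenol
Product: 10 6-[2,6-dimethoxy-4-(2,4,6-trimethoxyphenoxy)phenoxy]-2,3,4-trimethoxyphenol
Conditions: CuI (20 mol%), picolinic acid (40 mol%), K3PO4 (6 equiv), 9 (4 equiv), DMSO, 100 °C, Ar; 6 added by syringe pump over 8 h
Reagents that add atoms: none
Why: Ullmann-type diaryl ether synthesis catalysed by monovalent copper with a ligand suited to hindered phenols, in which the fourfold excess of the smaller, more electron-rich phenoxide of 9 and the low stationary concentration of 6 make cross-coupling outrun self-condensation of 6 through its own, more shielded hydroxyl.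

**Step 5**
Reactants: 10 6-[2,6-dimethoxy-4-(2,4,6-trimethoxyphenoxy)phenoxy]-2,3,4-trimethoxyphenol; 8 5-bromo-1,3-dimethoxy-2-[3,4,5-trimethoxy-2-(3,4,5-trimethoxyphenoxy)phenoxy]benzene
Product: 11 2-{4-[2-{4-[3,4,5-trimethoxy-2-(3,4,5-trimethoxyphenoxy)phenoxy]-3,5-dimethoxyphenoxy}-3,4,5-trimethoxyphenoxy]-3,5-dimethoxyphenoxy}-1,3,5-trimethoxybenzene
Conditions: CuI (30 mol%), picolinic acid (60 mol%), K3PO4 (3 equiv), 8 (1.2 equiv), DMSO, 110 °C, Ar, 48 h
Reagents that add atoms: none
Why: The same Ullmann coupling (monovalent copper phenoxide, oxidative addition of the aryl bromide, reductive elimination) works here because the bromide of 8 has two ortho hydrogens, so all steric demand sits on the 2,6-dioxygenated phenoxide of 10, and neither partner carries a second halide or hydroxyl.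

**Step 6**
Reactants: 11 the hexadeca-O-methyl ether
Product: 12 2-{4-[2-{4-[3,4,5-trihydroxy-2-(3,4,5-trihydroxyphenoxy)phenoxy]-3,5-dihydroxyphenoxy}-3,4,5-trihydroxyphenoxy]-3,5-dihydroxyphenoxy}benzene-1,3,5-triol
Conditions: BBr3 (40 equiv), CH2Cl2, −78 °C → rt, 24 h, Ar; degassed ice-water; Sephadex LH-20 (MeOH)
Reagents that add atoms: none
Why: Lewis-acid cleavage of aryl methyl ethers (boron complexation, bromide SN2 at methyl) removes all sixteen methyl groups, helped by chelation between vicinal oxygens, while the five diaryl ether bonds have no SN2-cleavable carbon and survive; no stereocentre is present to set or scramble.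

**Compound list**
1 | 2,3,4-trimethoxyphenol | COc1ccc(O)c(OC)c1OC | starting material
2 | 2,3,4,4-tetramethoxycyclohexa-2,5-dien-1-one | COC1=C(OC)C(OC)(OC)C=CC1=O | intermediate
3 | 4-bromo-2,6-dimethoxyphenol | COc1cc(Br)cc(OC)c1O | starting material
4 | 2,3,4-trimethoxyphenoxenium ion, i.e. (2,3-dimethoxy-4-oxocyclohexa-2,5-dien-1-ylidene)(methyl)oxonium, ion-paired to diphenyl phosphate | COC1=C(OC)C(=[O+]C)C=CC1=O | intermediate (not isolated)
5 | 6-(4-bromo-2,6-dimethoxyphenoxy)-2,3,4-trimethoxycyclohexa-2,4-dien-1-one (racemic at C6; the centre is lost on enolisation) | COC1=CC(Oc2c(OC)cc(Br)cc2OC)C(=O)C(OC)=C1OC | intermediate (not isolated)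
6 | 6-(4-bromo-2,6-dimethoxyphenoxy)-2,3,4-trimethoxyphenol | COc1cc(Oc2c(OC)cc(Br)cc2OC)c(O)c(OC)c1OC | intermediate
7 | (3,4,5-trimethoxyphenyl)boronic acid | COc1cc(B(O)O)cc(OC)c1OC | starting material
8 | 5-bromo-1,3-dimethoxy-2-[3,4,5-trimethoxy-2-(3,4,5-trimethoxyphenoxy)phenoxy]benzene | COc1cc(Oc2c(OC)cc(Br)cc2OC)c(Oc2cc(OC)c(OC)c(OC)c2)c(OC)c1OC | intermediate
9 | 2,4,6-trimethoxyphenol | COc1cc(OC)c(O)c(OC)c1 | starting material
10 | 6-[2,6-dimethoxy-4-(2,4,6-trimethoxyphenoxy)phenoxy]-2,3,4-trimethoxyphenol | COc1cc(OC)c(Oc2cc(OC)c(Oc3cc(OC)c(OC)c(OC)c3O)c(OC)c2)c(OC)c1 | intermediate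
11 | 2-{4-[2-{4-[3,4,5-trimethoxy-2-(3,4,5-trimethoxyphenoxy)phenoxy]-3,5-dimethoxyphenoxy}-3,4,5-trimethoxyphenoxy]-3,5-dimethoxyphenoxy}-1,3,5-trimethoxybenzene (hexadeca-O-methyl ether of the target) | COc1cc(OC)c(Oc2cc(OC)c(Oc3cc(OC)c(OC)c(OC)c3Oc3cc(OC)c(Oc4cc(OC)c(OC)c(OC)c4Oc4cc(OC)c(OC)c(OC)c4)c(OC)c3)c(OC)c2)c(OC)c1 | intermediate
12 | 2-{4-[2-{4-[3,4,5-trihydroxy-2-(3,4,5-trihydroxyphenoxy)phenoxy]-3,5-dihydroxyphenoxy}-3,4,5-trihydroxyphenoxy]-3,5-dihydroxyphenoxy}benzene-1,3,5-triol (achiral) | Oc1cc(O)c(Oc2cc(O)c(Oc3cc(O)c(O)c(O)c3Oc3cc(O)c(Oc4cc(O)c(O)c(O)c4Oc4cc(O)c(O)c(O)c4)c(O)c3)c(O)c2)c(O)c1 | target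

**Totals**
Total steps: 6. Longest linear sequence: 5 (1 → 2 → 6 → 8 or 10 → 11 → 12).

**Three steps most likely to fail**

Step 2 (the proposed new ketal aryloxylation). The risks are carbon attack by 3, or consumption of the electron-rich product 6 by a second phenoxenium ion. The fallback uses only known reactions: it sets out from 3 and 7 and comes back at 6, building the diaryl ether first and adding the oxygen afterwards. Chan–Lam coupling of 3 with 7 (Cu(OAc)2, pyridine, 4 Å MS, CH2Cl2, O2, rt) gives 5-bromo-1,3-dimethoxy-2-(3,4,5-trimethoxyphenoxy)benzene F1. Vilsmeier–Haack formylation (POCl3, DMF, 70 °C) takes place on the tetraoxygenated ring, ortho to the ether oxygen and para to a methoxy group (the brominated ring is less activated), through N-{[6-(4-bromo-2,6-dimethoxyphenoxy)-2,3,4-trimethoxyphenyl]methylidene}-N-methylmethanaminium chloride F2, which is not isolated. Aqueous NaOAc hydrolyses it to 6-(4-bromo-2,6-dimethoxyphenoxy)-2,3,4-trimethoxybenzaldehyde F3. Baeyer–Villiger (Dakin-type) oxidation with mCPBA (NaHCO3, CH2Cl2, rt) gives 6-(4-bromo-2,6-dimethoxyphenoxy)-2,3,4-trimethoxyphenyl formate F4, and K2CO3 in MeOH in the same flask releases 6. This costs three steps in place of steps 1 and 2.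

Step 5 (Ullmann coupling of two trimers at a very shielded phenol). The fallback replaces the high-temperature coupling of a halide by a room-temperature oxidative coupling of a boronic acid and attaches ring A last; it sets out from 8 and comes back at 11 without needing 10, so it also bypasses step 4. Bromine–lithium exchange on 8 (n-BuLi, THF, −78 °C) gives {3,5-dimethoxy-4-[3,4,5-trimethoxy-2-(3,4,5-trimethoxyphenoxy)phenoxy]phenyl}lithium F5, which is not isolated. Quenching with B(OiPr)3 and then aqueous HCl gives {3,5-dimethoxy-4-[3,4,5-trimethoxy-2-(3,4,5-trimethoxyphenoxy)phenoxy]phenyl}boronic acid F6. Chan–Lam coupling of F6 with phenol 6 under the step 3 conditions, which leave the bromide of 6 untouched, gives 5-bromo-2-{2-[3,5-dimethoxy-4-(3,4,5-trimethoxy-2-(3,4,5-trimethoxyphenoxy)phenoxy)phenoxy]-3,4,5-trimethoxyphenoxy}-1,3-dimethoxybenzene F7. Ullmann coupling of F7 with excess 9 (CuI, picolinic acid, K3PO4, DMSO, 100 °C), now with no competing phenol in the bromide, gives 11.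

Step 6 (sixteen-fold demethylation and isolation of an air-sensitive polyphenol). The fallback changes from direct isolation to capture and release; it sets out from 11 and comes back at 12. After BBr3 (CH2Cl2, −78 °C → rt) and methanol quench, crude 12 is not isolated but evaporated and peracetylated (Ac2O, pyridine, DMAP, rt) to the hexadecaacetate of 12 (every hydroxyl as its acetate) F8. F8 is stable to air and silica, so it can be purified by chromatography and crystallisation, and any partly methylated material can be separated and resubmitted. Acid methanolysis (HCl generated from AcCl in degassed MeOH, 40 °C, Ar) then gives 12 after evaporation of volatiles only.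

**Further compounds**
F1 | step 2 | 5-bromo-1,3-dimethoxy-2-(3,4,5-trimethoxyphenoxy)benzene | COc1cc(Oc2c(OC)cc(Br)cc2OC)cc(OC)c1OC
F2 | step 2 | N-{[6-(4-bromo-2,6-dimethoxyphenoxy)-2,3,4-trimethoxyphenyl]methylidene}-N-methylmethanaminium chloride (not isolated; counter-ion drawn as chloride) | COc1cc(Oc2c(OC)cc(Br)cc2OC)c(C=[N+](C)C)c(OC)c1OC.[Cl-]
F3 | step 2 | 6-(4-bromo-2,6-dimethoxyphenoxy)-2,3,4-trimethoxybenzaldehyde | COc1cc(Oc2c(OC)cc(Br)cc2OC)c(C=O)c(OC)c1OC
F4 | step 2 | 6-(4-bromo-2,6-dimethoxyphenoxy)-2,3,4-trimethoxyphenyl formate (not isolated) | COc1cc(Oc2c(OC)cc(Br)cc2OC)c(OC=O)c(OC)c1OC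
F5 | step 5 | {3,5-dimethoxy-4-[3,4,5-trimethoxy-2-(3,4,5-trimethoxyphenoxy)phenoxy]phenyl}lithium (not isolated) | COc1cc(Oc2c(OC)cc([Li])cc2OC)c(Oc2cc(OC)c(OC)c(OC)c2)c(OC)c1OC
F6 | step 5 | {3,5-dimethoxy-4-[3,4,5-trimethoxy-2-(3,4,5-trimethoxyphenoxy)phenoxy]phenyl}boronic acid | COc1cc(Oc2c(OC)cc(B(O)O)cc2OC)c(Oc2cc(OC)c(OC)c(OC)c2)c(OC)c1OC
F7 | step 5 | 5-bromo-2-{2-[3,5-dimethoxy-4-(3,4,5-trimethoxy-2-(3,4,5-trimethoxyphenoxy)phenoxy)phenoxy]-3,4,5-trimethoxyphenoxy}-1,3-dimethoxybenzene | COc1cc(Oc2c(OC)cc(Br)cc2OC)c(Oc2cc(OC)c(Oc3cc(OC)c(OC)c(OC)c3Oc3cc(OC)c(OC)c(OC)c3)c(OC)c2)c(OC)c1OC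
F8 | step 6 | hexadecaacetate of 12 (all sixteen hydroxyls acetylated) | CC(=O)Oc1cc(OC(C)=O)c(Oc2cc(OC(C)=O)c(Oc3cc(OC(C)=O)c(OC(C)=O)c(OC(C)=O)c3Oc3cc(OC(C)=O)c(Oc4cc(OC(C)=O)c(OC(C)=O)c(OC(C)=O)c4Oc4cc(OC(C)=O)c(OC(C)=O)c(OC(C)=O)c4)c(OC(C)=O)c3)c(OC(C)=O)c2)c(OC(C)=O)c1
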